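**Retrosynthetic overview** (eudesmane/germacrane numbering C1–C15 throughout; C11–C13 are the lactone carbons, C14 the C10 methyl, C15 the C4 methylene)

1. The ether oxygen of the target joins C5 and C10, the two ring-fusion carbons of a eudesmane. The oxepane ring (O, C5, C6, C7, C8, C9, C10), and with it the oxepinone ring (O, C10, C1, C2, C3, C4, C5), is therefore disconnected by taking this oxygen out of a C5–C10 bond: Criegee rearrangement of a eudesmanolide C5 perester, with the tertiary, allylic C10 as migrating group.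
2. The C4=C15 exocyclic methylene next to C5 is the mark of a singlet-oxygen ene reaction, which places the hydroperoxide on C5 of a 4(5)-ene.
3. The decalin, all fifteen skeletal carbons and the C7, C8 and C10 stereocentres come from (+)-alantolactone (chiral pool). C6 is set by α-epoxidation, the lactone is moved from O8 to O6 through an N-methoxy-N-methylamide, and O8 is angeloylated.
4. Ring order: the two carbocycles (bought), the 12,6-lactone (step 4), then both seven-membered ether rings in one ring expansion (step 10). No ring is closed after that.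
5. End game: ionic hydrogenation of the bridgehead ketal ester, desilylation, oxidation at C3.

Key step: step 10

Remark: (+)-alantolactone is taken as a purchasable sesquiterpene lactone; the C3 carbinol and the C5 hydroperoxide are drawn as the expected epimers, and both centres are later erased (C3) or overwritten (C5), so either epimer serves.

**Step 1**
Reactants: 1 (+)-alantolactone
Product: 2 8β-hydroxy-N-methoxy-N-methyleudesma-5,11(13)-dien-12-amide
Conditions: MeNH(OMe)·HCl, AlMe3, CH2Cl2, 0 °C to rt
Reagents that add atoms: N,O-dimethylhydroxylamine hydrochloride, CNOC.Cl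
Why: Weinreb aminolysis of the lactone by the aluminium amide (hard nucleophile, 1,2-attack, no free amine to add to the acrylate) should free O8 and park C12 as an amide that does not return to O8 under the basic conditions of step 2; no stereocentre is touched.

**Step 2**
Reactants: 2 8β-hydroxy-N-methoxy-N-methyleudesma-5,11(13)-dien-12-amide; 3 angelic acid
Product: 5 8β-angeloyloxy-N-methoxy-N-methyleudesma-5,11(13)-dien-12-amide, via mixed anhydride 4 (not isolated)
Conditions: 3, 2,4,6-trichlorobenzoyl chloride, Et3N, toluene, rt; then 2, DMAP, rt to 40 °C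
Reagents that add atoms: none
Why: Yamaguchi esterification should acylate the hindered axial 8β-alcohol near room temperature with little Z to E drift of the angelate; C8 keeps its configuration because only the O–H bond reacts.

**Step 3**
Reactants: 5 8β-angeloyloxy-N-methoxy-N-methyleudesma-5,11(13)-dien-12-amide
Product: 6 8β-angeloyloxy-5α,6α-epoxy-N-methoxy-N-methyleudesm-11(13)-en-12-amide
Conditions: mCPBA, CH2Cl2, 0 °C
Reagents that add atoms: mCPBA, OOC(=O)c1cccc(Cl)c1
Why: Prilezhaev epoxidation should take only the electron-rich trisubstituted C5=C6 alkene (acrylamide and angelate are electron-poor) and from the α face, opposite the β-methyl groups on C4 and C10 and the β substituents on C7 and C8, which sets the α oxygen at C6.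

**Step 4**
Reactants: 6 8β-angeloyloxy-5α,6α-epoxy-N-methoxy-N-methyleudesm-11(13)-en-12-amide
Product: 8 8β-angeloyloxyeudesma-4,11(13)-dien-12,6α-olide, via hydroxy amide 7 (not isolated)
Conditions: diethylaluminium 2,2,6,6-tetramethylpiperidide (from Et2AlCl and lithium 2,2,6,6-tetramethylpiperidide), toluene, 0 °C; then CSA, CH2Cl2, rt
Reagents that add atoms: none
Why: Epoxide-to-allylic-alcohol isomerisation by syn β-elimination with the aluminium amide should break the tertiary C5–O bond and take the α hydrogen at C4 (the only hydrogen on a carbon attached to C5, syn to the epoxide oxygen), giving the 4(5)-ene and the 6α-alcohol; acid-catalysed lactonisation onto the N-methoxyamide then closes the trans 12,6-lactone, and only O6 can close because O8 is acylated.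

**Step 5**
Reactants: 8 8β-angeloyloxyeudesma-4,11(13)-dien-12,6α-olide
Product: 9 8β-angeloyloxy-3-oxoeudesma-4,11(13)-dien-12,6α-olide
Conditions: CrO3, 3,5-dimethylpyrazole, CH2Cl2, −20 °C
Reagents that add atoms: chromium trioxide, O=[Cr](=O)=O
Why: Allylic C–H oxidation should convert C3, the only allylic ring methylene of the tetrasubstituted alkene, into the ketone of a conjugated enone, since the C15 methyl and the oxygen-bearing C6–H are oxidised much more slowly.

**Step 6**
Reactants: 9 8β-angeloyloxy-3-oxoeudesma-4,11(13)-dien-12,6α-olide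
Product: 10 8β-angeloyloxy-3-oxoeudesma-1,4,11(13)-trien-12,6α-olide
Conditions: DDQ, 1,4-dioxane, 100 °C
Reagents that add atoms: none
Why: DDQ dehydrogenation of a 4-en-3-one under neutral conditions should go through the 2(3)-enol and hydride loss from C1, the steroid-type route to cross-conjugated 1,4-dien-3-ones.

**Step 7**
Reactants: 10 8β-angeloyloxy-3-oxoeudesma-1,4,11(13)-trien-12,6α-olide
Product: 11 8β-angeloyloxy-3β-hydroxyeudesma-1,4,11(13)-trien-12,6α-olide
Conditions: NaBH4, CeCl3·7H2O, MeOH, −78 °C
Reagents that add atoms: none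
Why: Luche reduction should give fast 1,2-reduction of the dienone before the α-methylene lactone is touched, hydride entering from the α face opposite the angular methyl; the C3 centre is temporary and makes the C4=C5 alkene electron-rich for step 9.

**Step 8**
Reactants: 11 8β-angeloyloxy-3β-hydroxyeudesma-1,4,11(13)-trien-12,6α-olide
Product: 12 8β-angeloyloxy-3β-(tert-butyldimethylsilyloxy)eudesma-1,4,11(13)-trien-12,6α-olide
Conditions: TBSOTf, 2,6-lutidine, CH2Cl2, −78 °C
Reagents that add atoms: tert-butyldimethylsilyl triflate, CC(C)(C)[Si](C)(C)OS(=O)(=O)C(F)(F)F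
Why: Silyl ether formation under basic conditions should protect the acid-sensitive bis-allylic alcohol, and the bulky β-silyloxy group also shields the β face and deactivates H3 in the next step.

**Step 9**
Reactants: 12 8β-angeloyloxy-3β-(tert-butyldimethylsilyloxy)eudesma-1,4,11(13)-trien-12,6α-olide
Product: 13 8β-angeloyloxy-3β-(tert-butyldimethylsilyloxy)-5α-hydroperoxyeudesma-1,4(15),11(13)-trien-12,6α-olide
Conditions: O2, visible light, 5,10,15,20-tetraphenylporphyrin (cat.), CH2Cl2, −20 °C
Reagents that add atoms: dioxygen (as singlet oxygen), O=O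
Why: Schenck ene reaction of singlet oxygen with the only electron-rich alkene (tetrasubstituted C4=C5) should add oxygen to C5 from the α face (β face blocked by the C10 methyl and the 3β-silyloxy group); C10 has no hydrogen, H6 is on the β face and the hydrogen geminal to the silyloxy group is not abstracted, so hydrogen comes from C15 and the 4(15)-methylene results.

**Step 10**
Reactants: 13 8β-angeloyloxy-3β-(tert-butyldimethylsilyloxy)-5α-hydroperoxyeudesma-1,4(15),11(13)-trien-12,6α-olide
Product: 15 8β-angeloyloxy-3β-(tert-butyldimethylsilyloxy)-5-(4-nitrobenzoyloxy)-5,10-epoxygermacra-1,4(15),11(13)-trien-12,6α-olide (bridgehead ketal ester; C6, C7, C8, C10 as in 18, 3S), via peroxy ester 14 (not isolated)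
Conditions: 4-nitrobenzoyl chloride, pyridine, DMAP (cat.), CH2Cl2, 0 °C; then MeCN, rt
Reagents that add atoms: 4-nitrobenzoyl chloride, O=C(Cl)c1ccc(cc1)[N+](=O)[O-]
Why: Acylation of the tertiary hydroperoxide gives peroxy ester 14, which ionises at the O–O bond while C10, brought anti-periplanar by rotation about C5–O, shifts from C5 to the proximal oxygen (Criegee rearrangement); the bridgehead oxocarbenium ion at C5, stabilised by the ring oxygen and the C4=C15 alkene, is captured by the carboxylate to give the ketal ester. The closest known reaction is the Criegee rearrangement of 9-decalyl peresters to 11-oxabicyclo[4.4.1]undecan-1-yl esters, which is the same ring system. Both seven-membered ether rings, the oxepane (O, C5, C6, C7, C8, C9, C10) and the oxepine (O, C10, C1, C2, C3, C4, C5), are closed at once by ring expansion, a suprafacial 1,2-shift that inserts oxygen into the C5–C10 ring-fusion bond and unveils the ten-membered carbocycle. C10 migrates with retention, so the quaternary ether centre is inherited from alantolactone, and C5 is a bridgehead whose geometry is dictated by the bicycle, which makes the step convergent for either C5 epimer of the hydroperoxide. The step needs migration of C10 and not of C4 or C6 (Hock-type fragmentation): C10 is tertiary, allylic to C1=C2 and free of withdrawing groups, whereas C4 is an sp2 carbon next to the C3 silyloxy group and C6 carries the lactone oxygen.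

**Step 11**
Reactants: 15 the bridgehead ketal 4-nitrobenzoate
Product: 16 (3S,5S,6S,7R,8R,10S)-8-angeloyloxy-3-(tert-butyldimethylsilyloxy)-5,10-epoxygermacra-1,4(15),11(13)-trien-12,6-olide
Conditions: Et3SiH, TMSOTf (cat.), CH2Cl2, −78 °C
Reagents that add atoms: none
Why: Ionic hydrogenation of a ketal ester: the Lewis acid should ionise the bridgehead ester to the allyl-stabilised oxocarbenium ion much faster than the allylic silyl ether at this temperature, and the silane delivers hydride to the oxygen-bearing carbon C5 from the only open (outer) face of the bridgehead, which fixes C5.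

**Step 12**
Reactants: 16 the 3-silyl ether
Product: 17 (3S,5S,6S,7R,8R,10S)-8-angeloyloxy-3-hydroxy-5,10-epoxygermacra-1,4(15),11(13)-trien-12,6-olide
Conditions: HF·pyridine, THF, 0 °C to rt
Reagents that add atoms: none
Why: Fluoride-mediated desilylation under buffered, weakly acidic conditions should leave the angelate, the α-methylene lactone and the allylic ether bridge untouched.

**Step 13**
Reactants: 17 the C3 alcohol
Product: 18 target, (5S,6S,7R,8R,10S)-8-angeloyloxy-5,10-epoxy-3-oxogermacra-1,4(15),11(13)-trien-12,6-olide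
Conditions: Dess–Martin periodinane, pyridine, CH2Cl2, 0 °C to rt
Reagents that add atoms: none
Why: Dess–Martin oxidation of the bis-allylic alcohol under neutral conditions should give the cross-conjugated dienone without moving the exocyclic alkenes or isomerising the angelate; the C3 stereocentre is erased.

**Compound list**

1 | (+)-alantolactone, eudesma-5,11(13)-dien-12,8β-olide | C[C@H]1CCC[C@]2(C)C[C@H]3OC(=O)C(=C)[C@H]3C=C12 | starting material
2 | 8β-hydroxy-N-methoxy-N-methyleudesma-5,11(13)-dien-12-amide | C[C@H]1CCC[C@]2(C)C[C@@H](O)[C@@H](C(=C)C(=O)N(C)OC)C=C12 | intermediate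
3 | angelic acid, (Z)-2-methylbut-2-enoic acid | C/C=C(/C)C(=O)O | starting material
4 | angelic 2,4,6-trichlorobenzoic anhydride | C/C=C(/C)C(=O)OC(=O)c1c(Cl)cc(Cl)cc1Cl | intermediate (not isolated)
5 | 8β-angeloyloxy-N-methoxy-N-methyleudesma-5,11(13)-dien-12-amide | C[C@H]1CCC[C@]2(C)C[C@@H](OC(=O)/C(C)=C\C)[C@@H](C(=C)C(=O)N(C)OC)C=C12 | intermediate
6 | 8β-angeloyloxy-5α,6α-epoxy-N-methoxy-N-methyleudesm-11(13)-en-12-amide | C[C@H]1CCC[C@]2(C)C[C@@H](OC(=O)/C(C)=C\C)[C@@H](C(=C)C(=O)N(C)OC)[C@@H]3O[C@]123 | intermediate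
7 | 8β-angeloyloxy-6α-hydroxy-N-methoxy-N-methyleudesma-4,11(13)-dien-12-amide | CC1=C2[C@@H](O)[C@H](C(=C)C(=O)N(C)OC)[C@H](OC(=O)/C(C)=C\C)C[C@@]2(C)CCC1 | intermediate (not isolated)
8 | 8β-angeloyloxyeudesma-4,11(13)-dien-12,6α-olide | CC1=C2[C@H]3OC(=O)C(=C)[C@@H]3[C@H](OC(=O)/C(C)=C\C)C[C@@]2(C)CCC1 | intermediate
9 | 8β-angeloyloxy-3-oxoeudesma-4,11(13)-dien-12,6α-olide | CC1=C2[C@H]3OC(=O)C(=C)[C@@H]3[C@H](OC(=O)/C(C)=C\C)C[C@@]2(C)CCC1=O | intermediate
10 | 8β-angeloyloxy-3-oxoeudesma-1,4,11(13)-trien-12,6α-olide | CC1=C2[C@H]3OC(=O)C(=C)[C@@H]3[C@H](OC(=O)/C(C)=C\C)C[C@@]2(C)C=CC1=O | intermediate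
11 | 8β-angeloyloxy-3β-hydroxyeudesma-1,4,11(13)-trien-12,6α-olide | CC1=C2[C@H]3OC(=O)C(=C)[C@@H]3[C@H](OC(=O)/C(C)=C\C)C[C@@]2(C)C=C[C@@H]1O | intermediate
12 | 3β-tert-butyldimethylsilyl ether of 11 | CC1=C2[C@H]3OC(=O)C(=C)[C@@H]3[C@H](OC(=O)/C(C)=C\C)C[C@@]2(C)C=C[C@@H]1O[Si](C)(C)C(C)(C)C | intermediate
13 | 8β-angeloyloxy-3β-(tert-butyldimethylsilyloxy)-5α-hydroperoxyeudesma-1,4(15),11(13)-trien-12,6α-olide | C=C1[C@@H](O[Si](C)(C)C(C)(C)C)C=C[C@]2(C)C[C@@H](OC(=O)/C(C)=C\C)[C@H]3C(=C)C(=O)O[C@@H]3[C@@]12OO | intermediate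
14 | 5α-peroxy 4-nitrobenzoate of 13 | C=C1[C@@H](O[Si](C)(C)C(C)(C)C)C=C[C@]2(C)C[C@@H](OC(=O)/C(C)=C\C)[C@H]3C(=C)C(=O)O[C@@H]3[C@@]12OOC(=O)c1ccc(cc1)[N+](=O)[O-] | intermediate (not isolated)
15 | 8β-angeloyloxy-3β-(tert-butyldimethylsilyloxy)-5-(4-nitrobenzoyloxy)-5,10-epoxygermacra-1,4(15),11(13)-trien-12,6α-olide | C=C1C(=O)O[C@H]2[C@H]1[C@H](OC(=O)/C(C)=C\C)C[C@@]1(C)C=C[C@H](O[Si](C)(C)C(C)(C)C)C(=C)[C@]2(OC(=O)c3ccc(cc3)[N+](=O)[O-])O1 | intermediate
16 | (3S,5S,6S,7R,8R,10S)-8-angeloyloxy-3-(tert-butyldimethylsilyloxy)-5,10-epoxygermacra-1,4(15),11(13)-trien-12,6-olide | C=C1C(=O)O[C@H]2[C@H]1[C@H](OC(=O)/C(C)=C\C)C[C@@]1(C)C=C[C@H](O[Si](C)(C)C(C)(C)C)C(=C)[C@@H]2O1 | intermediate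
17 | (3S,5S,6S,7R,8R,10S)-8-angeloyloxy-3-hydroxy-5,10-epoxygermacra-1,4(15),11(13)-trien-12,6-olide | C=C1C(=O)O[C@H]2[C@H]1[C@H](OC(=O)/C(C)=C\C)C[C@@]1(C)C=C[C@H](O)C(=C)[C@@H]2O1 | intermediate
18 | (5S,6S,7R,8R,10S)-8-angeloyloxy-5,10-epoxy-3-oxogermacra-1,4(15),11(13)-trien-12,6-olide | C=C1C(=O)O[C@H]2[C@H]1[C@H](OC(=O)/C(C)=C\C)C[C@@]1(C)C=CC(=O)C(=C)[C@@H]2O1 | target

**Step count and risks**

Total step count: 13. Longest linear sequence: 13 steps from 1 (angelic acid 3 enters in step 2).

Steps most likely to fail: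

- **Step 10.** The wrong substituent may migrate (the C4 vinyl group, leading to Hock-type fragmentation of the C4–C5 bond), or the allylic hydroperoxide may transpose before it is acylated. Fallback, from 13 back to 16: reduction of 13 with PPh3 should give the tertiary alcohol 8β-angeloyloxy-3β-(tert-butyldimethylsilyloxy)-5α-hydroxyeudesma-1,4(15),11(13)-trien-12,6α-olide F1. Alkoxy-radical β-fragmentation of F1 (PhI(OAc)2, I2, visible light; the hypoiodite route known from 5-hydroxy steroids to 5,10-seco ketones) cleaves C5–C10 because this gives the tertiary allylic C10 radical. Oxidation of that radical and transannular capture of the C10 cation by the new C5 carbonyl oxygen, followed by acetate, should give the bridgehead ketal acetate 5-acetoxy-8β-angeloyloxy-3β-(tert-butyldimethylsilyloxy)-5,10-epoxygermacra-1,4(15),11(13)-trien-12,6α-olide F2. F2 is reduced with Et3SiH and TMSOTf as in step 11 to rejoin the route at 16.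
- **Step 2.** Acylation of the hindered axial alcohol may be slower than relactonisation to alantolactone, and the angelate may drift to the tiglate. Fallback, from 2 back to 5: esterification of 2 with 2-[bis(2,2,2-trifluoroethoxy)phosphoryl]propanoic acid (DCC, DMAP, CH2Cl2) should give the phosphonate ester 8β-{2-[bis(2,2,2-trifluoroethoxy)phosphoryl]propanoyloxy}-N-methoxy-N-methyleudesma-5,11(13)-dien-12-amide F3. Still–Gennari olefination of F3 with acetaldehyde (KN(SiMe3)2, 18-crown-6, THF, −78 °C) builds the Z-trisubstituted alkene on the ester and gives 5.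
- **Step 5.** The C–H oxidation may show poor site selectivity (attack at C15 or at the C6–H) or over-oxidise.

**Further compounds**

F1 | step 10 | 8β-angeloyloxy-3β-(tert-butyldimethylsilyloxy)-5α-hydroxyeudesma-1,4(15),11(13)-trien-12,6α-olide | C=C1[C@@H](O[Si](C)(C)C(C)(C)C)C=C[C@]2(C)C[C@@H](OC(=O)/C(C)=C\C)[C@H]3C(=C)C(=O)O[C@@H]3[C@@]12O
F2 | step 10 | 5-acetoxy-8β-angeloyloxy-3β-(tert-butyldimethylsilyloxy)-5,10-epoxygermacra-1,4(15),11(13)-trien-12,6α-olide | C=C1C(=O)O[C@H]2[C@H]1[C@H](OC(=O)/C(C)=C\C)C[C@@]1(C)C=C[C@H](O[Si](C)(C)C(C)(C)C)C(=C)[C@]2(OC(C)=O)O1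
F3 | step 2 | 8β-{2-[bis(2,2,2-trifluoroethoxy)phosphoryl]propanoyloxy}-N-methoxy-N-methyleudesma-5,11(13)-dien-12-amide (both epimers at the phosphonate carbon) | C[C@H]1CCC[C@]2(C)C[C@@H](OC(=O)C(C)P(=O)(OCC(F)(F)F)OCC(F)(F)F)[C@@H](C(=C)C(=O)N(C)OC)C=C12
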